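At the reading of 25.0 s the red run holds 11.8% of its Z as L, just short of the 12% asked of the flask, so I get the crossing time from the readings in two ways.

- red: Z 0.70 M; D 0.525 M; run made earlier
- flask: Z 0.35 M; D 0.525 M; time 15 min

red run (percent of the Z charged)

| time / s | L / % | G / % |
|---|---|---|
| 10.0 | 5.5 | 9.0 |
| 15.0 | 8.6 | 13.3 |
| 25.0 | 11.8 | 20.6 |
| 40.0 | 15.2 | 30.0 |
| 50.0 | 16.5 | 34.8 |
| 80.0 | 16.2 | 46.4 |
| 90.0 | 16.5 | 49.5 |

(readings scatter by 0.3 percentage points)

- what is said of G includes Q
- Q is a solid; its amount is given per volume of the solution
- steps that have been proposed: Z <-> L; Z -> G; D + L <-> X; Q <-> G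

* time, not beyond 15 min, at which the flask holds most L
* the amount of L, in percent of the Z charged, at that time
* the first time at which L reaches 12%, in the same percent, in min

First I replace the rise of L up to that reading by its mean slope, which gives 25.4 s. Then I draw the straight line between that reading and the next, which gives 25.9 s. The mean lands earlier, and it is the one that cheats, because past that reading L climbs at half its mean slope. With 0.2 percentage points still to climb, the cheat costs 0.500 s, so I read 0.432 min for the red run, a reading that carries the scatter of the readings.

Both numbers belong to the red run. To carry them over I need the cost, the percent of its own D that a flask loses for each percent of its Z held as X. By the step D + L <-> X this is the Z charge over the D charge: 1.33 in the red run and 0.667 in the flask. If D stays near its charge, which is 0.525 M in both the red run and the flask, capture of L is pseudo-first-order and the percent curve of L can be copied from the red run to the flask, and on that condition I commit to the same time for the flask.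

The forecast gives 0.44 min, slightly later than my figure, and a peak of 16.4% at 1.2 min, holding that “every step is effectively first order in the Z-derived species”. It takes X in the red run as about 6 percent by 90.0 s, which at the cost of that run means 8.00% of D, and at the cost of the flask the same percent of X would mean 4.00%.

The flask reaches the level at 0.430 min and peaks at 16.5% at 1.15 min.

    Z ⇌ L (K = 0.530, k = 0.00720 s⁻¹)
    Z → G (k = 0.0100 s⁻¹)
    D + L ⇌ X (K = 1.30 M⁻¹, k = 0.00800 M⁻¹ s⁻¹)
    Q ⇌ G, rate k4*(cs4 - [G]) while solid is left; crystals form when [G] > cs4 (solubility = 0.290 M, k = 0.360 s⁻¹)

At 1.50 min the flask holds 3.90% as X, which at its cost means a loss of 2.60% of D, and its D stands at 97.4%. The neighbour with 2.1 M of D has a cost of 0.167, so its 6.37% as X at 15.0 min takes 1.06% of its D, which stands at 98.9%.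

All runs are calculated on assumed constants, and the scatter is random.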